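The target, filixic acid ABP, is cut between the bridging CH2 on the propionylfilicinic ring (ring C) and C-5 of the central butyrylphloroglucinol ring (ring B). In one operation propionylfilicinic acid is aminomethylated at its only ring C–H, the Mannich base expels dimethylamine, and the liberated 6-methylene triketone is captured by the two-ring phenol norflavaspidic acid AB (rings A and B). This joins three components through two C–C bonds, the second one uniting the halves. The step exploits C-5 of ring B, the sole unsubstituted aromatic carbon, flanked by the C-4 and C-6 hydroxyls, as the only carbon nucleophile of that partner. The precursors are a two-ring phenol, a monocyclic enolic triketone and an iminium salt.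

Key step: step 5

Assumption: every enolic triketone ring is drawn in the tautomer used for the target. These tautomers interconvert freely, and the target holds no stereocentre, so no step has to set configuration.

Step 1
Reactants: 1 2',4',6'-trihydroxyacetophenone (phloroacetophenone)
Product: 2 acetylfilicinic acid (2-acetyl-3,5-dihydroxy-4,4-dimethylcyclohexa-2,5-dien-1-one)
Conditions: MeI (2.2 equiv), NaOMe (3.2 equiv), MeOH, 0 °C to rt; then aq. HCl
Reagents that add atoms: iodomethane, CI
Why: Dearomative geminal C-methylation of the phloroglucinol polyanion, in which the first methyl makes its carbon the most electron-rich site, the second enters there and locks the ring as an enolic triketone whose delocalised anion is a poorer nucleophile, so limiting MeI should hold the sequence at the dimethyl stage.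

Step 2
Reactants: 3 2',4',6'-trihydroxypropiophenone (flopropione)
Product: 4 propionylfilicinic acid (3,5-dihydroxy-4,4-dimethyl-2-propanoylcyclohexa-2,5-dien-1-one)
Conditions: MeI (2.2 equiv), NaOMe (3.2 equiv), MeOH, 0 °C to rt; then aq. HCl
Reagents that add atoms: iodomethane, CI
Why: The same dearomative geminal C-methylation as in step 1, applied to the propionyl homologue.

Step 3
Reactants: 5 phloroglucinol (benzene-1,3,5-triol)
Product: 6 phlorobutyrophenone (1-(2,4,6-trihydroxyphenyl)butan-1-one)
Conditions: butanoyl chloride (1.05 equiv), AlCl3 (3 equiv), CH2Cl2/MeNO2, 0 to 40 °C; then ice/aq. HCl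
Reagents that add atoms: butanoyl chloride, CCCC(=O)Cl
Why: Friedel–Crafts acylation of a very electron-rich arene, in which the chelated acyl group deactivates the ring so the reaction should stop after one acylation.

Step 4
Reactants: 2 acetylfilicinic acid; 6 phlorobutyrophenone (3 equiv, excess recovered)
Product: 9 norflavaspidic acid AB, via Mannich base 7 (not isolated), via methylene triketone 8 (not isolated)
Conditions: 2 added slowly to [Me2N=CH2]I (1.0 equiv), MeCN, -10 °C to rt; then 6 (3 equiv), NaOAc (1.0 equiv), 40 °C; dilute aq. HCl wash
Reagents that add atoms: Eschenmoser's salt (N,N-dimethylmethyleneiminium iodide), C[N+](C)=C.[I-]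
Why: Mannich reaction at the only ring C–H of 2, E1cB loss of dimethylamine once acetate frees the enolate, and Friedel–Crafts-type conjugate addition (carba-Betti coupling) of one of the two equivalent free positions of 6 to 8, with the excess of 6 favouring single substitution.

Step 5
Reactants: 4 propionylfilicinic acid; 9 norflavaspidic acid AB
Product: 12 filixic acid ABP (target), via Mannich base 10 (not isolated), via methylene triketone 11 (not isolated)
Conditions: 4 added slowly to [Me2N=CH2]I (1.0 equiv), MeCN, -10 °C to rt, until 4 is consumed; then 9 (1.0 equiv), NaOAc (1.0 equiv), 40 °C; dilute aq. HCl wash, crystallisation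
Reagents that add atoms: Eschenmoser's salt (N,N-dimethylmethyleneiminium iodide), C[N+](C)=C.[I-]
Why: The enolic C-6–H of 4, its only ring C–H, attacks the iminium ion (Mannich reaction) to give 10 as a latent hydroiodide, and acetate then frees the enolate, which expels dimethylamine (E1cB) and releases the cross-conjugated 6-methylene triketone 11 slowly and at low concentration. C-5 of ring B of 9, ortho to the C-4 and C-6 hydroxyls and para to the C-2 hydroxyl, adds to the exocyclic CH2 of 11 in a Friedel–Crafts-type conjugate addition, and rearomatisation of ring B with enolisation of ring C gives 12 with the new CH2–C-5 bond. The closest known reaction type is the carba-Betti (Mannich base) methylene bridging of cyclic enolic di- and triketones with acylphloroglucinols, the laboratory form of the biogenetic capture of alkylidene triketones. No ring is closed and no stereocentre is created. The step needs cross-coupling over homo-coupling and a single site of attack, and these are secured by converting 4 completely into 10 before 9 is added, so that no free 4 remains to intercept 11, and by the fact that ring A of 9 has no C–H left and ring B only one. It also needs the existing A–B bridge to stay in place, which the near-neutral acetate/dimethylammonium buffer and the mild temperature should secure by keeping retro-Michael (rottlerone-type) exchange slow.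

Compound list
1 | 2',4',6'-trihydroxyacetophenone (phloroacetophenone) | CC(=O)c1c(O)cc(O)cc1O | starting material
2 | acetylfilicinic acid, 2-acetyl-3,5-dihydroxy-4,4-dimethylcyclohexa-2,5-dien-1-one | CC(=O)C1=C(O)C(C)(C)C(O)=CC1=O | intermediate
3 | 2',4',6'-trihydroxypropiophenone (flopropione) | CCC(=O)c1c(O)cc(O)cc1O | starting material
4 | propionylfilicinic acid, 3,5-dihydroxy-4,4-dimethyl-2-propanoylcyclohexa-2,5-dien-1-one | CCC(=O)C1=C(O)C(C)(C)C(O)=CC1=O | intermediate
5 | phloroglucinol, benzene-1,3,5-triol | Oc1cc(O)cc(O)c1 | starting material
6 | phlorobutyrophenone, 1-(2,4,6-trihydroxyphenyl)butan-1-one | CCCC(=O)c1c(O)cc(O)cc1O | intermediate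
7 | Mannich base of 2, 2-acetyl-6-[(dimethylamino)methyl]-3,5-dihydroxy-4,4-dimethylcyclohexa-2,5-dien-1-one (formed as its hydroiodide) | CC(=O)C1=C(O)C(C)(C)C(O)=C(CN(C)C)C1=O | intermediate
8 | methylene triketone of 2, 2-acetyl-3-hydroxy-4,4-dimethyl-6-methylidenecyclohex-2-ene-1,5-dione | CC(=O)C1=C(O)C(C)(C)C(=O)C(=C)C1=O | intermediate
9 | norflavaspidic acid AB, 2-acetyl-6-[(3-butanoyl-2,4,6-trihydroxyphenyl)methyl]-3,5-dihydroxy-4,4-dimethylcyclohexa-2,5-dien-1-one | CCCC(=O)c1c(O)cc(O)c(CC2=C(O)C(C)(C)C(O)=C(C(C)=O)C2=O)c1O | intermediate
10 | Mannich base of 4, 6-[(dimethylamino)methyl]-3,5-dihydroxy-4,4-dimethyl-2-propanoylcyclohexa-2,5-dien-1-one (formed as its hydroiodide) | CCC(=O)C1=C(O)C(C)(C)C(O)=C(CN(C)C)C1=O | intermediate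
11 | methylene triketone of 4, 3-hydroxy-4,4-dimethyl-6-methylidene-2-propanoylcyclohex-2-ene-1,5-dione | CCC(=O)C1=C(O)C(C)(C)C(=O)C(=C)C1=O | intermediate
12 | filixic acid ABP: butyrylphloroglucinol ring B carrying at C-3 the CH2-linked acetylfilicinic ring A and at C-5 the CH2-linked propionylfilicinic ring C | CCCC(=O)c1c(O)c(CC2=C(O)C(C)(C)C(O)=C(C(C)=O)C2=O)c(O)c(CC2=C(O)C(C)(C)C(O)=C(C(=O)CC)C2=O)c1O | target

Total step count: 5
Longest linear sequence: 3 steps (1 to 2 to 9 to 12, or 5 to 6 to 9 to 12)

Steps most likely to fail

Risk 1 (step 5): The liberated amine may trigger retro-Michael cleavage and re-addition at the A–B bridge, which would scramble the acyl pattern. The methylene triketone may also be lost to self-condensation, or to homo-coupling after partial retro-Mannich reversal. The fallback sets out from 4 and comes back to the route at 12. It releases the same electrophile without any amine. Compound 4 is condensed with aqueous formaldehyde and thiophenol (EtOH, catalytic Et3N, 50 °C) to give 6-(phenylthiomethyl)propionylfilicinic acid F1. This is oxidised with mCPBA (1.0 equiv, CH2Cl2, -40 °C) to 6-(phenylsulfinylmethyl)propionylfilicinic acid F2. Compound 9 is then added and the mixture is warmed to rt. The sulfoxide loses benzenesulfenic acid and gives 11 in a neutral medium, and C-5 of ring B captures it as in step 5.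

Risk 2 (step 4): Substitution may run on at the second free position of ring B, so that the precious triketone is consumed twice on one arene, and the large excess of 6 may be tedious to remove. The fallback sets out from 6 and comes back at 9. It inverts the roles of donor and acceptor and settles mono-functionalisation before the fragments meet. Compound 6 is treated with [Me2N=CH2]I (1.0 equiv, CH2Cl2, -20 °C) to give 3-[(dimethylamino)methyl]phlorobutyrophenone F3. Its hydroiodide should separate from solution and can be freed of doubly aminomethylated material by crystallisation. Heating F3 with 2 in dioxane at 90 °C expels dimethylamine and gives the ring B ortho-quinone methide F4. The enolic C-6 of 2 attacks F4 in a Michael addition to give 9.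

Risk 3 (step 2): Methylation may continue to a third or fourth C-methyl group, go to oxygen, or distribute the two methyls over C-3 and C-5 instead of placing both on one carbon, which would leave a difficult separation of homologues. The fallback sets out from 2 and comes back at 4. Only one dearomative methylation, that of the crystalline acetyl member, then has to be mastered, and the acyl group is installed after dearomatisation. Compound 2 is deacetylated by retro-Claisen cleavage (6 M HCl, reflux) to filicinic acid F5. This is treated with propanoic acid, DCC and DMAP (CH2Cl2, rt), which forms the filicinic acid enol propanoate F6. DMAP-mediated O-to-C acyl migration then carries F6 on to 4.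

Further compounds
F1 | step 5 | 6-(phenylthiomethyl)propionylfilicinic acid | CCC(=O)C1=C(O)C(C)(C)C(O)=C(CSc2ccccc2)C1=O
F2 | step 5 | 6-(phenylsulfinylmethyl)propionylfilicinic acid (racemic at sulfur) | CCC(=O)C1=C(O)C(C)(C)C(O)=C(CS(=O)c2ccccc2)C1=O
F3 | step 4 | 3-[(dimethylamino)methyl]phlorobutyrophenone | CCCC(=O)c1c(O)cc(O)c(CN(C)C)c1O
F4 | step 4 | ring B ortho-quinone methide | CCCC(=O)C1=C(O)C(=C)C(=O)C=C1O
F5 | step 2 | filicinic acid | CC1(C)C(O)=CC(=O)C=C1O
F6 | step 2 | filicinic acid enol propanoate | CCC(=O)OC1=CC(=O)C=C(O)C1(C)C
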